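**Remarks (assumptions)**
- Ring A is the acyloxy-cyclohexenedione ring: C1 (C(Me)O-acyl), C2 (C=O), C3 (=CH), C4 (C–OMe), C5 (quaternary C), C6 (C=O). Ring B is the aminocyclohexadienone ring: C1 (ring C=O), C2 (C–CH2), C3 (C–OMe), C4 (C–acyl), C5 (C–NH2), C6 (C(Me)OH).
- As drawn, both 2-methylbutanoyl groups are (R), ring A is (1R,5R) and ring B is (6R). (R)-2-Methylbutanoic acid, (R)-lactic acid and (R)-lactamide are taken as commercial.
- Enolised compounds are drawn as one tautomer. Some descriptors change along the route when a substituent changes (for example bromine) although the spatial arrangement is kept; the SMILES strings are the reference.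

**Retrosynthetic overview**
1. Gilluone B 26 ⇐ C5(ring A)–CH2 bond: Michael addition of ring A dienolate 16 (C3 blocked by Br, removed last) to the aza-quinone methide from ring B sulfone 23.
2. Ring B (22) ⇐ key step: 2-pyranone 8 + lactamide-derived lactim ether 19; one operation makes C1–C6 and C4–C5 of ring B, sets C6 and delivers the nitrogen.
3. Ring A (16) ⇐ triketone 14 by a bromination-triggered C→O shift of the 2-methylbutanoyl group; 14 ⇐ 2-pyranone 9 + lactic acid dioxolanone 12 (the same ring transformation in the oxygen series).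
4. Enabling feature: in ring B the segment C1(=O)–C2=C3(OMe)–C4–C(=O)-sec-butyl is a ring-opened 4-methoxy-6-sec-butyl-2-pyranone (pyranone O1 = side-chain ketone oxygen) and C5(NH2)–C6(Me)(OH) is a lactamide unit, so the pyranone is an internal activated ester that releases the C4 nucleophile.
5. Ring order: pyranone ring (step 2) → carbocyclic ring A (step 7) and ring B (step 11), each by skeletal rearrangement of a pyranone → union of the rings (step 13).

Key step: step 11

**Route**

Step 1
Reactants: 1 (2R)-2-methylbutanoic acid; 2 2,2,6-trimethyl-4H-1,3-dioxin-4-one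
Product: 4 2,2-dimethyl-6-[(3R)-3-methyl-2-oxopentyl]-4H-1,3-dioxin-4-one, via acyl imidazole 3 (not isolated)
Conditions: 1, CDI, THF, 23 °C; added to 2 + LiN(i-Pr)2 (2.2 equiv each), THF, −78 → −40 °C; AcOH
Reagents that add atoms: 1,1'-carbonyldiimidazole, O=C(n1ccnc1)n1ccnc1 (imidazolyl group of 3)
Why: C-acylation of the γ-lithiated dioxinone with the acyl imidazole (vinylogous Claisen condensation); the excess dienolate deprotonates the product at its doubly activated CH2, so the α-stereocentre of the acyl group should not be enolised.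

Step 2
Reactants: 4 2,2-dimethyl-6-[(3R)-3-methyl-2-oxopentyl]-4H-1,3-dioxin-4-one
Product: 6 6-[(2R)-butan-2-yl]-4-hydroxy-2H-pyran-2-one, via acylketene 5 (not isolated)
Conditions: toluene, 110 °C
Reagents that add atoms: none
Why: Thermal retro-hetero-Diels–Alder loss of acetone gives the acylketene, which the enol of the remote ketone traps (acylketene lactonisation) under neutral conditions that leave the sec-butyl centre untouched.

Step 3
Reactants: 6 6-[(2R)-butan-2-yl]-4-hydroxy-2H-pyran-2-one
Product: 7 6-[(2R)-butan-2-yl]-4-hydroxy-3-[(phenylsulfanyl)methyl]-2H-pyran-2-one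
Conditions: (CH2O)n, PhSH, piperidine (cat.), AcOH (cat.), EtOH, 60 °C
Reagents that add atoms: formaldehyde (as paraformaldehyde), C=O; thiophenol, Sc1ccccc1
Why: Three-component Knoevenagel/thia-Michael reaction at the nucleophilic C3 of the 4-hydroxy-2-pyranone; thiophenol traps the 3-methylene intermediate and so prevents methylene-bis-pyranone formation.

Step 4
Reactants: 7 6-[(2R)-butan-2-yl]-4-hydroxy-3-[(phenylsulfanyl)methyl]-2H-pyran-2-one
Product: 8 6-[(2R)-butan-2-yl]-4-methoxy-3-[(phenylsulfanyl)methyl]-2H-pyran-2-one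
Conditions: Me2SO4, K2CO3, acetone, 56 °C
Reagents that add atoms: dimethyl sulfate, COS(=O)(=O)OC
Why: O-Methylation of the vinylogous acid (Williamson-type alkylation), which with K2CO3/Me2SO4 should give the 4-methoxy-2-pyranone and fixes the ring B and ring A methyl ether before any ring transformation.

Step 5
Reactants: 8 6-[(2R)-butan-2-yl]-4-methoxy-3-[(phenylsulfanyl)methyl]-2H-pyran-2-one
Product: 9 6-[(2R)-butan-2-yl]-4-methoxy-3-methyl-2H-pyran-2-one
Conditions: Raney Ni (W-2), EtOH, 23 °C
Reagents that add atoms: none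
Why: Raney nickel hydrogenolysis of the allylic C–S bond (desulfurisation) turns the thiomethyl handle into the C-methyl group that ring A needs.

Step 6
Reactants: 10 (2R)-2-hydroxypropanoic acid; 11 2,2-dimethylpropanal
Product: 12 (2R,5R)-2-tert-butyl-5-methyl-1,3-dioxolan-4-one
Conditions: TsOH (cat.), H2SO4 (cat.), pentane, reflux, Dean–Stark; recrystallisation (pentane, −78 °C)
Reagents that add atoms: none
Why: Acid-catalysed acetalisation of the α-hydroxy acid with pivaldehyde; the cis acetal is expected to predominate and its acetal carbon stores the configuration of lactic acid (self-regeneration of stereocentres).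

Step 7
Reactants: 12 (2R,5R)-2-tert-butyl-5-methyl-1,3-dioxolan-4-one; 9 6-[(2R)-butan-2-yl]-4-methoxy-3-methyl-2H-pyran-2-one
Product: 14 (6R)-5,6-dihydroxy-3-methoxy-2,6-dimethyl-4-[(2R)-2-methylbutanoyl]cyclohexa-2,4-dien-1-one, via dienolate 13 (not isolated)
Conditions: 12, LiN(i-Pr)2, THF, −78 °C; 9, −78 → 23 °C; AcOH, H2O
Reagents that add atoms: none
Why: Proposed new method: the lithium enolate of 12 (electrophiles enter trans to tert-butyl) should add to the lactone carbonyl of 9, ring opening should release the enolate of the sec-butyl ketone, and its α-carbon should close the carbocycle by a Dieckmann-type 6-exo-trig attack on the dioxolanone carbonyl with loss of pivaldehyde, which sets C6 of 14 as (R); the closest known reactions are the aldol, alkylation and acylation reactions of this dioxolanone enolate, carbanion-induced ring transformations of 2-pyranones and the Staunton–Weinreb annulation.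

Step 8
Reactants: 14 (6R)-5,6-dihydroxy-3-methoxy-2,6-dimethyl-4-[(2R)-2-methylbutanoyl]cyclohexa-2,4-dien-1-one
Product: 16 (1R)-3-bromo-2-hydroxy-4-methoxy-1,5-dimethyl-6-oxocyclohexa-2,4-dien-1-yl (2R)-2-methylbutanoate, via bromotriketone 15 (not isolated)
Conditions: NBS (1.0 equiv), CH2Cl2, 0 °C; then Et3N (0.1 equiv), 23 °C
Reagents that add atoms: N-bromosuccinimide, O=C1CCC(=O)N1Br
Why: Electrophilic bromination of the enolised β-triketone at C4 makes the 2-methylbutanoyl ketone non-enolisable, and the neighbouring tertiary hydroxyl should then cleave it by an intramolecular retro-Claisen reaction through a five-membered hemiketal (deacylative bromination with internal acyl capture); this esterifies the hindered alcohol without touching its configuration and leaves bromine on the ring carbon that must not be alkylated in step 13.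

Step 9
Reactants: 17 (2R)-2-hydroxypropanamide; 11 2,2-dimethylpropanal
Product: 18 (2S,5R)-2-tert-butyl-5-methyl-1,3-oxazolidin-4-one
Conditions: TsOH (cat.), toluene, reflux, Dean–Stark; crystallisation of the cis isomer
Reagents that add atoms: none
Why: Acid-catalysed N,O-acetalisation of the α-hydroxy amide with pivaldehyde (oxazolidinone formation); the cis isomer is purified so that the acetal carbon is one defined (2S) centre.

Step 10
Reactants: 18 (2S,5R)-2-tert-butyl-5-methyl-1,3-oxazolidin-4-one
Product: 19 (2S,5R)-2-tert-butyl-4-methoxy-5-methyl-2,5-dihydro-1,3-oxazole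
Conditions: Me3OBF4, CH2Cl2, 23 °C; aq. Na2CO3
Reagents that add atoms: trimethyloxonium tetrafluoroborate, C[O+](C)C.F[B-](F)(F)F
Why: O-Alkylation of the secondary lactam with the trialkyloxonium salt gives the lactim ether, the oxygen analogue of the 1-Boc-2-tert-butyl-4-methoxy-2,5-dihydroimidazole glycine template.

Step 11
Reactants: 19 (2S,5R)-2-tert-butyl-4-methoxy-5-methyl-2,5-dihydro-1,3-oxazole; 8 6-[(2R)-butan-2-yl]-4-methoxy-3-[(phenylsulfanyl)methyl]-2H-pyran-2-one
Product: 22 (6R)-5-amino-6-hydroxy-3-methoxy-6-methyl-4-[(2R)-2-methylbutanoyl]-2-[(phenylsulfanyl)methyl]cyclohexa-2,4-dien-1-one, via dienolate 20 (not isolated), via bicyclic aminal 21 (not isolated)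
Conditions: 19, LiN(i-Pr)2, THF, −78 °C; 8, −78 → 23 °C; AcOH/NaOAc buffer (pH 4), THF–H2O, 23 °C
Reagents that add atoms: none
Why: Proposed new method: the lithium aza-enolate of 19 (planar at C5, one face covered by tert-butyl) should add to the lactone carbonyl of 8, the tetrahedral intermediate opening with loss of the ring oxygen as a ketone enolate (first bond, C1–C6 of ring B), and the dienolate carbon so released should add to the lactim ether carbon with loss of methoxide (second bond, C4–C5), after which the buffered work-up hydrolyses the tert-butyl N,O-acetal of 21. The closest known reactions are the trans-selective reactions of the lithiated 1-Boc-2-tert-butyl-4-methoxy-2,5-dihydroimidazole lactim ether with electrophiles, carbanion-induced ring transformations of 2-pyranones, the Staunton–Weinreb annulation and the condensation of lactim ethers with C–H acids. Ring B is closed by a 6-exo-trig addition of the enolate carbon to the C=N bond; the oxazolidine ring of 21 is only carried along from the template and is opened again. The one new stereocentre, C6, is set in the first bond formation by the acetal carbon C2 of 19: the acyl group enters trans to tert-butyl, which with the (2S) template gives (6R). The step needs 1,2-addition at the lactone carbonyl and not attack at C4 or C6 or deprotonation of the sec-butyl methine; the 4-methoxy group deactivates C4, the α-branched sec-butyl group shields C6, and a hard lithium aza-enolate at −78 °C favours the carbonyl. It also needs C- and not O-cyclisation of the dienolate, which the six- against eight-membered ring size secures, and the nitrile-like lactim carbon places the nitrogen on C5 without any later amination.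

Step 12
Reactants: 22 (6R)-5-amino-6-hydroxy-3-methoxy-6-methyl-4-[(2R)-2-methylbutanoyl]-2-[(phenylsulfanyl)methyl]cyclohexa-2,4-dien-1-one
Product: 23 (6R)-5-amino-2-[(benzenesulfonyl)methyl]-6-hydroxy-3-methoxy-6-methyl-4-[(2R)-2-methylbutanoyl]cyclohexa-2,4-dien-1-one
Conditions: (NH4)6Mo7O24·4H2O (cat.), 30% H2O2, EtOH, 0 → 23 °C
Reagents that add atoms: hydrogen peroxide, OO
Why: Molybdate-catalysed peroxide oxidation of the sulfide to the sulfone, selective for sulfur over the push–pull double bonds, turns the handle into a sulfinate leaving group.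

Step 13
Reactants: 23 (6R)-5-amino-2-[(benzenesulfonyl)methyl]-6-hydroxy-3-methoxy-6-methyl-4-[(2R)-2-methylbutanoyl]cyclohexa-2,4-dien-1-one; 16 (1R)-3-bromo-2-hydroxy-4-methoxy-1,5-dimethyl-6-oxocyclohexa-2,4-dien-1-yl (2R)-2-methylbutanoate
Product: 25 (1S,5R)-5-{[(5R)-4-amino-5-hydroxy-2-methoxy-5-methyl-3-[(2R)-2-methylbutanoyl]-6-oxocyclohexa-1,3-dien-1-yl]methyl}-3-bromo-4-methoxy-1,5-dimethyl-2,6-dioxocyclohex-3-en-1-yl (2R)-2-methylbutanoate, via aza-quinone methide 24 (not isolated)
Conditions: Cs2CO3, DMF, 0 → 40 °C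
Reagents that add atoms: none
Why: Base-induced 1,6-elimination of benzenesulfinate from the N-deprotonated vinylogous amide should give the aza-quinone methide, to which the caesium dienolate of 16 adds through C5 (Michael addition; C3 is blocked by bromine and O-alkylation is reversible) on the face opposite to the acyloxy group at C1, which should set (5R).

Step 14
Reactants: 25 (1S,5R)-5-{[(5R)-4-amino-5-hydroxy-2-methoxy-5-methyl-3-[(2R)-2-methylbutanoyl]-6-oxocyclohexa-1,3-dien-1-yl]methyl}-3-bromo-4-methoxy-1,5-dimethyl-2,6-dioxocyclohex-3-en-1-yl (2R)-2-methylbutanoate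
Product: 26 Gilluone B
Conditions: Pd(PPh3)4 (5 mol %), Bu3SnH, THF, 23 °C
Reagents that add atoms: none
Why: Palladium-catalysed hydrodebromination of the vinyl bromide with tributyltin hydride (oxidative addition to zerovalent palladium, hydride transfer, reductive elimination) should remove the blocking group without touching the esters, the enaminone or the tertiary α-oxygenated ketones.

**Compound list**
1 | (2R)-2-methylbutanoic acid | CC[C@@H](C)C(=O)O | starting material
2 | 2,2,6-trimethyl-4H-1,3-dioxin-4-one | CC1=CC(=O)OC(C)(C)O1 | starting material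
3 | (2R)-1-(1H-imidazol-1-yl)-2-methylbutan-1-one | CC[C@@H](C)C(=O)n1ccnc1 | intermediate
4 | 2,2-dimethyl-6-[(3R)-3-methyl-2-oxopentyl]-4H-1,3-dioxin-4-one | CC[C@@H](C)C(=O)CC1=CC(=O)OC(C)(C)O1 | intermediate
5 | (6R)-6-methyloct-1-ene-1,3,5-trione (acylketene) | CC[C@@H](C)C(=O)CC(=O)C=C=O | intermediate
6 | 6-[(2R)-butan-2-yl]-4-hydroxy-2H-pyran-2-one | CC[C@@H](C)C1=CC(O)=CC(=O)O1 | intermediate
7 | 6-[(2R)-butan-2-yl]-4-hydroxy-3-[(phenylsulfanyl)methyl]-2H-pyran-2-one | CC[C@@H](C)C1=CC(O)=C(CSc2ccccc2)C(=O)O1 | intermediate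
8 | 6-[(2R)-butan-2-yl]-4-methoxy-3-[(phenylsulfanyl)methyl]-2H-pyran-2-one | CC[C@@H](C)C1=CC(OC)=C(CSc2ccccc2)C(=O)O1 | intermediate
9 | 6-[(2R)-butan-2-yl]-4-methoxy-3-methyl-2H-pyran-2-one | CC[C@@H](C)C1=CC(OC)=C(C)C(=O)O1 | intermediate
10 | (2R)-2-hydroxypropanoic acid ((R)-lactic acid) | C[C@@H](O)C(=O)O | starting material
11 | 2,2-dimethylpropanal (pivaldehyde) | CC(C)(C)C=O | starting material
12 | (2R,5R)-2-tert-butyl-5-methyl-1,3-dioxolan-4-one (cis) | C[C@@H]1C(=O)O[C@@H](O1)C(C)(C)C | intermediate
13 | lithium dienolate of the C5-acylated dioxolanone: (2R,5S)-2-tert-butyl-5-[(6R)-3-methoxy-2,6-dimethyl-5-oxooct-2-enoyl]-5-methyl-1,3-dioxolan-4-one, acyl carbonyl and C4 of the chain cis on the C2=C3 bond | [Li+].CC[C@@H](C)/C([O-])=C/C(OC)=C(C)\C(=O)[C@]1(C)O[C@@H](C(C)(C)C)OC1=O | intermediate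
14 | (6R)-5,6-dihydroxy-3-methoxy-2,6-dimethyl-4-[(2R)-2-methylbutanoyl]cyclohexa-2,4-dien-1-one | CC1=C(OC)C(C(=O)[C@H](C)CC)=C(O)[C@@](C)(O)C1=O | intermediate
15 | (6S)-4-bromo-6-hydroxy-3-methoxy-2,6-dimethyl-4-[(2R)-2-methylbutanoyl]cyclohex-2-ene-1,5-dione (C4 epimers; C6 arrangement as in 14) | CC1=C(OC)C(Br)(C(=O)[C@H](C)CC)C(=O)[C@@](C)(O)C1=O | intermediate
16 | (1R)-3-bromo-2-hydroxy-4-methoxy-1,5-dimethyl-6-oxocyclohexa-2,4-dien-1-yl (2R)-2-methylbutanoate | CC[C@@H](C)C(=O)O[C@]1(C)C(O)=C(Br)C(OC)=C(C)C1=O | intermediate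
17 | (2R)-2-hydroxypropanamide ((R)-lactamide) | C[C@@H](O)C(N)=O | starting material
18 | (2S,5R)-2-tert-butyl-5-methyl-1,3-oxazolidin-4-one (cis) | C[C@@H]1C(=O)N[C@@H](O1)C(C)(C)C | intermediate
19 | (2S,5R)-2-tert-butyl-4-methoxy-5-methyl-2,5-dihydro-1,3-oxazole | C[C@@H]1C(OC)=N[C@@H](O1)C(C)(C)C | intermediate
20 | lithium dienolate of (6R)-1-[(2S,5R)-2-tert-butyl-4-methoxy-5-methyl-2,5-dihydro-1,3-oxazol-5-yl]-3-methoxy-6-methyl-2-[(phenylsulfanyl)methyl]oct-2-ene-1,5-dione, C1 and C4 cis on the C2=C3 bond | [Li+].CC[C@@H](C)/C([O-])=C/C(OC)=C(CSc1ccccc1)\C(=O)[C@]2(C)O[C@@H](C(C)(C)C)N=C2OC | intermediate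
21 | (2S,7aR)-2-tert-butyl-5-methoxy-7a-methyl-4-[(2R)-2-methylbutanoyl]-6-[(phenylsulfanyl)methyl]-2,3-dihydro-1,3-benzoxazol-7(7aH)-one | c1ccccc1SCC2=C(OC)C(C(=O)[C@H](C)CC)=C3N[C@H](C(C)(C)C)O[C@@]3(C)C2=O | intermediate
22 | (6R)-5-amino-6-hydroxy-3-methoxy-6-methyl-4-[(2R)-2-methylbutanoyl]-2-[(phenylsulfanyl)methyl]cyclohexa-2,4-dien-1-one | c1ccccc1SCC2=C(OC)C(C(=O)[C@H](C)CC)=C(N)[C@@](C)(O)C2=O | intermediate
23 | (6R)-5-amino-2-[(benzenesulfonyl)methyl]-6-hydroxy-3-methoxy-6-methyl-4-[(2R)-2-methylbutanoyl]cyclohexa-2,4-dien-1-one | O=S(=O)(CC1=C(OC)C(C(=O)[C@H](C)CC)=C(N)[C@@](C)(O)C1=O)c1ccccc1 | intermediate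
24 | (6R)-6-hydroxy-5-imino-3-methoxy-6-methyl-2-methylidene-4-[(2R)-2-methylbutanoyl]cyclohex-3-en-1-one (aza-quinone methide) | C=C1C(=O)[C@](C)(O)C(=N)C(C(=O)[C@H](C)CC)=C1OC | intermediate
25 | (1S,5R)-5-{[(5R)-4-amino-5-hydroxy-2-methoxy-5-methyl-3-[(2R)-2-methylbutanoyl]-6-oxocyclohexa-1,3-dien-1-yl]methyl}-3-bromo-4-methoxy-1,5-dimethyl-2,6-dioxocyclohex-3-en-1-yl (2R)-2-methylbutanoate (3-bromo-gilluone B; C1 arrangement as in 26) | CC[C@@H](C)C(=O)O[C@]1(C)C(=O)C(Br)=C(OC)[C@@](C)(CC2=C(OC)C(C(=O)[C@H](C)CC)=C(N)[C@@](C)(O)C2=O)C1=O | intermediate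
26 | Gilluone B: (1R,5R)-5-{[(5R)-4-amino-5-hydroxy-2-methoxy-5-methyl-3-[(2R)-2-methylbutanoyl]-6-oxocyclohexa-1,3-dien-1-yl]methyl}-4-methoxy-1,5-dimethyl-2,6-dioxocyclohex-3-en-1-yl (2R)-2-methylbutanoate | CC[C@@H](C)C(=O)O[C@]1(C)C(=O)C=C(OC)[C@@](C)(CC2=C(OC)C(C(=O)[C@H](C)CC)=C(N)[C@@](C)(O)C2=O)C1=O | target

**Step count**
Total: 14 steps. Longest linear sequence: 9 steps (steps 1, 2, 3, 4, 5, 7, 8, 13, 14).

**The three steps most likely to fail**

1. Step 11 (carries the label). The aza-enolate may attack C6 of the pyranone in a conjugate sense, or may abstract the sec-butyl methine proton of 8, which would also erode the configuration of the side chain. The closure onto the lactim ether may be slow, so that the open dienolate decomposes, and the product anion may lose thiophenolate.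
Fallback by known chemistry, setting out from 1 and coming back at 22: 1 is converted into (2R)-2-methylbutanoyl chloride F1 ((COCl)2, cat. DMF). Friedel–Crafts acylation of 5-methoxy-2-methylbenzene-1,3-diol with F1 (BF3·OEt2 or AlCl3) gives (2R)-1-(2,4-dihydroxy-6-methoxy-3-methylphenyl)-2-methylbutan-1-one F2; the two free ring positions of the phenol are equivalent. Catalytic enantioselective hydroxylative dearomatisation at the methyl-bearing carbon between the two hydroxyls ([Cu(MeCN)4]PF6, monovalent copper, with the sparteine enantiomer that gives (6R), O2; or a flavin-dependent monooxygenase) gives (6R)-5,6-dihydroxy-3-methoxy-6-methyl-4-[(2R)-2-methylbutanoyl]cyclohexa-2,4-dien-1-one F3. Thiomethylation of its C2–H (paraformaldehyde, PhSH) gives (6R)-5,6-dihydroxy-3-methoxy-6-methyl-4-[(2R)-2-methylbutanoyl]-2-[(phenylsulfanyl)methyl]cyclohexa-2,4-dien-1-one F4. The C5 enol oxygen is then exchanged for nitrogen through the enol triflate F5 (PhNTf2, Et3N; then NH3, MeOH), which gives 22. In this reserve route the site of nitrogen entry is not fixed by construction and has to be proven, which is why it is not the first choice.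

2. Step 7 (carries the label). The same competition between carbonyl addition, conjugate addition and proton transfer applies, and the dioxolanone enolate may decompose on warming before the second C–C bond is formed.
Fallback by known chemistry, setting out from 1 and coming back at 14: ketone F2, made through F1 as described above, is thiomethylated at its remaining ring position (paraformaldehyde, PhSH) to (2R)-1-{2,4-dihydroxy-6-methoxy-3-methyl-5-[(phenylsulfanyl)methyl]phenyl}-2-methylbutan-1-one F6. Raney Ni desulfurisation gives (2R)-1-(2,4-dihydroxy-6-methoxy-3,5-dimethylphenyl)-2-methylbutan-1-one F7. The same copper–sparteine–O2 or enzymatic hydroxylative dearomatisation at the methyl-bearing carbon between the two hydroxyls should give 14.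

3. Step 13. The dienolate of 16 may be alkylated on oxygen, or may add on the face syn to the acyloxy group (C5 epimer). Bromine may be transferred from 16 to the sulfinate or to the enaminone, and the elimination of sulfinate may be incomplete.
Fallback, setting out from 23 and coming back at 25: 23 is treated with NaOMe in MeOH (elimination, then addition of methanol) to give the methyl ether (6R)-5-amino-6-hydroxy-3-methoxy-2-(methoxymethyl)-6-methyl-4-[(2R)-2-methylbutanoyl]cyclohexa-2,4-dien-1-one F8. F8 and 16 are then joined under Sc(OTf)3 catalysis (CH2Cl2, 23 °C) through the methoxy-stabilised allylic cation; this cationic alkylation is reversible at oxygen and should funnel to the C5-alkylated product 25.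

**Further compounds**
F1 | step 11 | (2R)-2-methylbutanoyl chloride | CC[C@@H](C)C(Cl)=O
F2 | step 11 | (2R)-1-(2,4-dihydroxy-6-methoxy-3-methylphenyl)-2-methylbutan-1-one | CC[C@@H](C)C(=O)c1c(O)c(C)c(O)cc1OC
F3 | step 11 | (6R)-5,6-dihydroxy-3-methoxy-6-methyl-4-[(2R)-2-methylbutanoyl]cyclohexa-2,4-dien-1-one | O=C1C=C(OC)C(C(=O)[C@H](C)CC)=C(O)[C@@]1(C)O
F4 | step 11 | (6R)-5,6-dihydroxy-3-methoxy-6-methyl-4-[(2R)-2-methylbutanoyl]-2-[(phenylsulfanyl)methyl]cyclohexa-2,4-dien-1-one | c1ccccc1SCC2=C(OC)C(C(=O)[C@H](C)CC)=C(O)[C@@](C)(O)C2=O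
F5 | step 11 | (6R)-6-hydroxy-3-methoxy-6-methyl-4-[(2R)-2-methylbutanoyl]-1-oxo-2-[(phenylsulfanyl)methyl]cyclohexa-2,4-dien-5-yl trifluoromethanesulfonate | c1ccccc1SCC2=C(OC)C(C(=O)[C@H](C)CC)=C(OS(=O)(=O)C(F)(F)F)[C@@](C)(O)C2=O
F6 | step 7 | (2R)-1-{2,4-dihydroxy-6-methoxy-3-methyl-5-[(phenylsulfanyl)methyl]phenyl}-2-methylbutan-1-one | CC[C@@H](C)C(=O)c1c(O)c(C)c(O)c(CSc2ccccc2)c1OC
F7 | step 7 | (2R)-1-(2,4-dihydroxy-6-methoxy-3,5-dimethylphenyl)-2-methylbutan-1-one | CC[C@@H](C)C(=O)c1c(O)c(C)c(O)c(C)c1OC
F8 | step 13 | (6R)-5-amino-6-hydroxy-3-methoxy-2-(methoxymethyl)-6-methyl-4-[(2R)-2-methylbutanoyl]cyclohexa-2,4-dien-1-one | COCC1=C(OC)C(C(=O)[C@H](C)CC)=C(N)[C@@](C)(O)C1=O
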